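The meeting opened on a leftover: at the last reading of the cedar run, at 10.0 h, 63% of the electrophile still stood, much as at 4.00 h. The analyst noted that if one nucleophile served one electrophile, the cedar charge would carry 74.0% of the electrophile through, yet the reading shows 37.0%, half of that. The kineticist replied that two nucleophiles per electrophile fit the other runs as well. Larch reads 65.0% reacted against 65.0% by that count, and birch 76.0% against 74.0%, within the scatter.

| flask | electrophile | nucleophile | remark | time |
|---|---|---|---|---|
| cedar | 0.50 M | 0.37 M | run made earlier |  |
| larch | 0.50 M | 0.65 M | run made earlier |  |
| birch | 0.50 M | 0.74 M | run made earlier |  |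
| Tuesday's | 0.50 M | 0.450 M |  | 15 h |
| Wednesday's | 0.50 M | 1.00 M |  | 15 h |
| Friday's | 0.50 M | 0.680 M |  | 15 h |

- cedar (time / h: electrophile / %, target / %): 1.33: 72, 23; 4.00: 63, 26; 6.00: 66, 26; 10.0: 63, 23
- larch (time / h: electrophile / %, target / %): 1.33: 54, 39; 4.00: 39, 45; 6.00: 35, 43; 10.0: 35, 47
- birch (time / h: electrophile / %, target / %): 1.33: 46, 42; 4.00: 31, 51; 6.00: 27, 52; 10.0: 24, 53

(readings scatter by 2 percentage points)



* part of the electrophile that has reacted at the end, Tuesday's
* part of the electrophile that has reacted at the end, Wednesday's
* part of the electrophile that has reacted at the end, Friday's
* what raising the concentration of nucleophile from its lowest to its highest value here does to the part of the electrophile that has reacted (changes below 5 percentage points count as none) (it rises / no change / it falls)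

The chair proposed exactly two equivalents as the zero of the scale, which is Wednesday's flask, with a ceiling of 100%. Below that zero the nucleophile is the limiting reagent. For Tuesday's flask the ceiling, the nucleophile charged over twice the electrophile charged, is 45.0%, and for Friday's flask it is 68.0%. The kineticist added that the larch readings were level by 6.00 h, earlier than the 15 h allowed here, so Tuesday's and Friday's flasks should reach their ceilings.

Wednesday's flask needed a rate as well. My own reckoning, as secretary, assumes the rate follows the product of the two reagents, which stay in step at the zero. What is left then falls as one over one plus time over the first half-time. The birch run read about half of its electrophile left at 1.33 h, so I took that as the half-time for Wednesday's flask, which gives 8.14% left and 91.9% reacted. I expect this estimate to be low, as Wednesday's flask holds more nucleophile than birch. The reacted part should therefore rise across the range by far more than 5 percentage points.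

The forecast gives 45%, 95% and 68% for Tuesday's, Wednesday's and Friday's flasks, with the trend it rises, holding that “each electrophile appears to use two nucleophiles”; its Wednesday figure stands above my 91.9%. The flasks gave 45.1%, 95.3% and 67.5% in that order, and on the trend it rises, by 50 points.

    nucleophile + acid set free ⇌ protonated nucleophile, settled at all times (K = 10000 M⁻¹)
    electrophile + nucleophile ⇌ acid set free + target (K = 0.640, k = 4.30 × 10⁻⁴ M⁻¹ s⁻¹)
    target → over-reaction product (k = 2.70 × 10⁻⁷ s⁻¹)
    target ⇌ isomer of the product (K = 0.480, k = 1.30 × 10⁻⁴ s⁻¹)

In Tuesday's flask the half-life of the electrophile by its forward step taken by itself, the other concentrations as charged, is 1.0 h, short against the 15 h, and at the end 0.97% of the charged nucleophile is unbound, less than the 55% of the charged electrophile still there, with 0.220 M standing as protonated nucleophile and the reacted part level with the ceiling of 45.0%. A neighbour of Wednesday's flask, charged with 1.2 M of electrophile, has a ceiling of 41.7%, and it gave 41.8%.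

(The runs stem from a simulated flask for substances that don't exist, noise included.)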